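**Plan**
- Ring B of agrimol B is a 2-acyl-4,6-bis(arylmethyl)benzene-1,3,5-triol. Its six ring carbons, three oxygens and the acyl carbonyl are the folded form of C1–C7 of a 3,5,7-trioxodecanoate carrying the arms on C2 and C4, which is what allows a Claisen closure.
- Cuts, in retrosynthetic order: the four benzyl C–O bonds; the ring B bond C1–C6 (acyl-bearing ring carbon to a neighbouring C–OH carbon); the two C–CH2Ar bonds at chain C2 and C4; chain bond C4–C5; chain bond C6–C7.
- Forward: the ring A/C arm is made as a benzylic bromide from 2,4,6-trihydroxytoluene (steps 1–6). The C5–C10 unit with C7 masked as a dioxolane (steps 7–8) is joined to methyl acetoacetate (step 9).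
- Both arms are then attached with carbonate base (step 10), so the butanoyl ketones of the arms never meet a strong base; unmasking (step 11), closure of ring B (step 12) and debenzylation (step 13) follow.
- The only stereocentre (C8 of the chain, the α-carbon of the 2-methylbutanoyl group) comes from (S)-2-methylbutanoic acid and is never enolised; C2 and C4 are epimer mixtures that vanish on aromatisation.

Key step: step 12

Remark: chain numbering is C1 = ester carbon to C10 = terminal methyl of the sec-butyl group; Ar = 2,6-bis(benzyloxy)-3-butanoyl-4-methoxy-5-methylphenyl, attached through its C1.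
Remark: compounds 17–21 are expected as keto–enol mixtures, and 18–21 as epimer mixtures at the arm-bearing carbons; they are drawn as keto forms without configuration there.

Step 1
Reactants: 1 2-methylbenzene-1,3,5-triol (2,4,6-trihydroxytoluene); 2 butanoyl chloride
Product: 3 1-(2,4,6-trihydroxy-3-methylphenyl)butan-1-one
Conditions: AlCl3, PhNO2/CH2Cl2, 0 °C → rt; aq HCl
Reagents that add atoms: none
Why: Friedel–Crafts C-acylation of the very nucleophilic phloroglucinol nucleus, whose two free ring positions are equivalent and which is deactivated against a second acylation once the first acyl group is in place.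

Step 2
Reactants: 3 1-(2,4,6-trihydroxy-3-methylphenyl)butan-1-one
Product: 4 1-[4,6-bis(benzyloxy)-2-hydroxy-3-methylphenyl]butan-1-one
Conditions: BnBr (2.1 equiv), K2CO3, acetone, reflux
Reagents that add atoms: benzyl bromide, BrCc1ccccc1
Why: Williamson etherification in which the para hydroxyl (most acidic) and the less hindered ortho hydroxyl next to ring hydrogen should react, while the hydroxyl wedged between methyl and acyl stays free in its strong hydrogen bond to the ketone.

Step 3
Reactants: 4 1-[4,6-bis(benzyloxy)-2-hydroxy-3-methylphenyl]butan-1-one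
Product: 5 1-[4,6-bis(benzyloxy)-2-methoxy-3-methylphenyl]butan-1-one
Conditions: MeI, K2CO3, DMF, 50 °C
Reagents that add atoms: iodomethane, CI
Why: Williamson O-methylation of the remaining chelated phenol under more forcing conditions, with a base too weak to enolise the butanoyl ketone.

Step 4
Reactants: 5 1-[4,6-bis(benzyloxy)-2-methoxy-3-methylphenyl]butan-1-one
Product: 7 2,6-bis(benzyloxy)-3-butanoyl-4-methoxy-5-methylbenzaldehyde, via aryl iminium salt 6 (not isolated)
Conditions: POCl3, DMF, 0 → 40 °C; aq NaOAc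
Reagents that add atoms: N,N-dimethylformamide, CN(C)C=O (formyl carbon); water, O (aldehyde oxygen)
Why: Vilsmeier–Haack formylation at the only free ring position, which is ortho to both benzyloxy groups and para to methoxy, while the ketone is twisted out of conjugation by its two ortho substituents and so deactivates little and is too hindered to react itself.

Step 5
Reactants: 7 2,6-bis(benzyloxy)-3-butanoyl-4-methoxy-5-methylbenzaldehyde
Product: 8 1-[2,4-bis(benzyloxy)-3-(hydroxymethyl)-6-methoxy-5-methylphenyl]butan-1-one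
Conditions: NaBH4 (0.5 equiv), THF/MeOH, −20 °C
Reagents that add atoms: none
Why: Chemoselective borohydride reduction, the aldehyde being reduced far faster than the di-ortho-substituted aryl ketone at low temperature with limited hydride.

Step 6
Reactants: 8 1-[2,4-bis(benzyloxy)-3-(hydroxymethyl)-6-methoxy-5-methylphenyl]butan-1-one
Product: 9 1-[2,4-bis(benzyloxy)-3-(bromomethyl)-6-methoxy-5-methylphenyl]butan-1-one
Conditions: CBr4, PPh3, CH2Cl2, 0 °C; short silica plug, used at once
Reagents that add atoms: tetrabromomethane, BrC(Br)(Br)Br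
Why: Appel bromination under neutral conditions suits this electron-rich benzylic alcohol, and the fully substituted ring cannot alkylate itself.

Step 7
Reactants: 10 (2S)-2-methylbutanoic acid; 11 2,2-dimethyl-1,3-dioxane-4,6-dione (Meldrum's acid)
Product: 13 (4S)-N-methoxy-N,4-dimethyl-3-oxohexanamide, via acyl Meldrum's acid 12 (not isolated)
Conditions: DCC, DMAP, CH2Cl2, 0 °C → rt; filter, aq KHSO4 wash; then MeNH(OMe)·HCl, Et3N, toluene, 85 °C
Reagents that add atoms: N,O-dimethylhydroxylamine hydrochloride, CNOC.Cl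
Why: Carbodiimide-mediated C-acylation of Meldrum's acid followed by thermal loss of acetone and CO2 to an acylketene that the amine traps (aminolysis of an acyl Meldrum's acid), with the stereocentre untouched because neither intermediate enolises toward it.

Step 8
Reactants: 13 (4S)-N-methoxy-N,4-dimethyl-3-oxohexanamide
Product: 14 2-{2-[(2S)-butan-2-yl]-1,3-dioxolan-2-yl}-N-methoxy-N-methylacetamide
Conditions: TMSOCH2CH2OTMS, TMSOTf (cat.), CH2Cl2, −78 → −20 °C; pyridine quench
Reagents that add atoms: 1,2-bis(trimethylsilyloxy)ethane, C[Si](C)(C)OCCO[Si](C)(C)C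
Why: Noyori ketalisation under aprotic, low-temperature conditions, chosen over hot acidic ketalisation so that the ketone is not enolised toward the adjacent stereocentre.

Step 9
Reactants: 14 2-{2-[(2S)-butan-2-yl]-1,3-dioxolan-2-yl}-N-methoxy-N-methylacetamide; 15 methyl 3-oxobutanoate (methyl acetoacetate)
Product: 17 methyl 6-{2-[(2S)-butan-2-yl]-1,3-dioxolan-2-yl}-3,5-dioxohexanoate, via acetoacetate dianion 16 (not isolated)
Conditions: 15 (1.5 equiv), NaH, THF, 0 °C; n-BuLi, 0 °C; then 14, −78 → 0 °C; aq NH4Cl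
Reagents that add atoms: none
Why: γ-Acylation of the acetoacetate dianion by a Weinreb amide (forms chain bond C4–C5), where the chelated tetrahedral adduct survives until work-up and so prevents both over-addition and quenching of the dianion by the diketo ester.

Step 10
Reactants: 17 methyl 6-{2-[(2S)-butan-2-yl]-1,3-dioxolan-2-yl}-3,5-dioxohexanoate; 9 1-[2,4-bis(benzyloxy)-3-(bromomethyl)-6-methoxy-5-methylphenyl]butan-1-one (2.05 equiv)
Product: 19 methyl 2,4-bis(ArCH2)-6-{2-[(2S)-butan-2-yl]-1,3-dioxolan-2-yl}-3,5-dioxohexanoate, via C4-monoalkylated diketo ester 18 (not isolated)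
Conditions: K2CO3, acetone, 0 → 40 °C
Reagents that add atoms: none
Why: C-Alkylation of β-dicarbonyl enolates at the only two carbonate-acidic carbons (C2 and C4, C6 being silenced by the ketal); each carbon becomes a hindered methine after taking one bulky arm so the second bromide should go to the other carbon, and because the arms are identical the order does not matter.

Step 11
Reactants: 19 methyl 2,4-bis(ArCH2)-6-{2-[(2S)-butan-2-yl]-1,3-dioxolan-2-yl}-3,5-dioxohexanoate
Product: 20 methyl (8S)-2,4-bis(ArCH2)-8-methyl-3,5,7-trioxodecanoate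
Conditions: 2 M HCl, THF, rt
Reagents that add atoms: water, O
Why: Acid-catalysed acetal hydrolysis that leaves benzyl ethers, aryl methyl ether and methyl ester intact, the freed C7 ketone enolising toward the doubly activated C6 and not toward C8.

Step 12
Reactants: 20 methyl (8S)-2,4-bis(ArCH2)-8-methyl-3,5,7-trioxodecanoate
Product: 22 (2S)-1-[3,5-bis(ArCH2)-2,4,6-trihydroxyphenyl]-2-methylbutan-1-one (tetra-O-benzyl agrimol B), via cyclohexane-1,3,5-trione tautomer 21 (not isolated)
Conditions: Mg(OMe)2 (5 equiv), MeOH/THF, 65 °C; then 1 M HCl, 0 °C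
Reagents that add atoms: none
Why: Mg(OMe)2 turns 20 into magnesium chelates of its β-dicarbonyl units, the C6 methylene between C5 and C7 being the most acidic and only unsubstituted carbon acid; its carbanion adds to the C1 ester carbonyl, methoxide leaves, and trione 21 enolises irreversibly to the benzene-1,3,5-triol, whose magnesium phenoxide is the thermodynamic sink. The closest known reaction type is the Claisen (Dieckmann-type) cyclisation of 3,5,7-trioxo esters to acylphloroglucinols under magnesium methoxide. Ring B closes by a 6-exo-trig acyl substitution (enolendo) that forms the C1–C6 bond. No stereocentre is created: the C2/C4 epimers converge on the planar ring, and C8 keeps its configuration because C7 sits in the chelated C5–C7 enolate and, after closure, in a phenoxide-conjugated ketone. The selectivity needed is C-acylation at C1 over aldol closure of C2 onto C7 and over O-acylation to a pyranone lactone; the arm on C2 means an aldol adduct would carry a quaternary carbon, could not aromatise and should revert, C7 is α-branched and tied up as enolate, and any lactone should be reopened by methoxide and drained to the aromatic product.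

Step 13
Reactants: 22 (2S)-1-[3,5-bis(ArCH2)-2,4,6-trihydroxyphenyl]-2-methylbutan-1-one
Product: 23 agrimol B, (2S)-1-(3,5-bis{[3-butanoyl-2,6-dihydroxy-4-methoxy-5-methylphenyl]methyl}-2,4,6-trihydroxyphenyl)-2-methylbutan-1-one
Conditions: H2 (1 atm), Pd/C, EtOAc/MeOH, rt
Reagents that add atoms: none
Why: Hydrogenolysis of the four benzyl aryl ethers over palladium metal on carbon, under which the hydrogen-bonded aryl ketones, the diarylmethane links and the stereocentre should be untouched.

**Compound list**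
1 | 2-methylbenzene-1,3,5-triol (2,4,6-trihydroxytoluene) | Cc1c(O)cc(O)cc1O | starting material
2 | butanoyl chloride | CCCC(=O)Cl | starting material
3 | 1-(2,4,6-trihydroxy-3-methylphenyl)butan-1-one | CCCC(=O)c1c(O)cc(O)c(C)c1O | intermediate
4 | 1-[4,6-bis(benzyloxy)-2-hydroxy-3-methylphenyl]butan-1-one | CCCC(=O)c1c(OCc2ccccc2)cc(OCc2ccccc2)c(C)c1O | intermediate
5 | 1-[4,6-bis(benzyloxy)-2-methoxy-3-methylphenyl]butan-1-one | CCCC(=O)c1c(OCc2ccccc2)cc(OCc2ccccc2)c(C)c1OC | intermediate
6 | N-{[2,6-bis(benzyloxy)-3-butanoyl-4-methoxy-5-methylphenyl]methylidene}-N-methylmethanaminium dichlorophosphate | CCCC(=O)c1c(OCc2ccccc2)c(C=[N+](C)C)c(OCc2ccccc2)c(C)c1OC.[O-]P(=O)(Cl)Cl | intermediate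
7 | 2,6-bis(benzyloxy)-3-butanoyl-4-methoxy-5-methylbenzaldehyde | CCCC(=O)c1c(OCc2ccccc2)c(C=O)c(OCc2ccccc2)c(C)c1OC | intermediate
8 | 1-[2,4-bis(benzyloxy)-3-(hydroxymethyl)-6-methoxy-5-methylphenyl]butan-1-one | CCCC(=O)c1c(OCc2ccccc2)c(CO)c(OCc2ccccc2)c(C)c1OC | intermediate
9 | 1-[2,4-bis(benzyloxy)-3-(bromomethyl)-6-methoxy-5-methylphenyl]butan-1-one | CCCC(=O)c1c(OCc2ccccc2)c(CBr)c(OCc2ccccc2)c(C)c1OC | intermediate
10 | (2S)-2-methylbutanoic acid | CC[C@H](C)C(=O)O | starting material
11 | 2,2-dimethyl-1,3-dioxane-4,6-dione (Meldrum's acid) | CC1(C)OC(=O)CC(=O)O1 | starting material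
12 | 5-[(2S)-1-hydroxy-2-methylbutylidene]-2,2-dimethyl-1,3-dioxane-4,6-dione | CC[C@H](C)C(O)=C1C(=O)OC(C)(C)OC1=O | intermediate
13 | (4S)-N-methoxy-N,4-dimethyl-3-oxohexanamide | CC[C@H](C)C(=O)CC(=O)N(C)OC | intermediate
14 | 2-{2-[(2S)-butan-2-yl]-1,3-dioxolan-2-yl}-N-methoxy-N-methylacetamide | CC[C@H](C)C1(CC(=O)N(C)OC)OCCO1 | intermediate
15 | methyl 3-oxobutanoate | CC(=O)CC(=O)OC | starting material
16 | sodium lithium dienolate (dianion) of methyl 3-oxobutanoate | [Li+].[Na+].C=C([O-])C=C([O-])OC | intermediate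
17 | methyl 6-{2-[(2S)-butan-2-yl]-1,3-dioxolan-2-yl}-3,5-dioxohexanoate | CC[C@H](C)C1(CC(=O)CC(=O)CC(=O)OC)OCCO1 | intermediate
18 | methyl 4-{[2,6-bis(benzyloxy)-3-butanoyl-4-methoxy-5-methylphenyl]methyl}-6-{2-[(2S)-butan-2-yl]-1,3-dioxolan-2-yl}-3,5-dioxohexanoate | CC[C@H](C)C1(CC(=O)C(Cc2c(OCc3ccccc3)c(C(=O)CCC)c(OC)c(C)c2OCc2ccccc2)C(=O)CC(=O)OC)OCCO1 | intermediate
19 | methyl 2,4-bis{[2,6-bis(benzyloxy)-3-butanoyl-4-methoxy-5-methylphenyl]methyl}-6-{2-[(2S)-butan-2-yl]-1,3-dioxolan-2-yl}-3,5-dioxohexanoate | CC[C@H](C)C1(CC(=O)C(Cc2c(OCc3ccccc3)c(C(=O)CCC)c(OC)c(C)c2OCc2ccccc2)C(=O)C(Cc2c(OCc3ccccc3)c(C(=O)CCC)c(OC)c(C)c2OCc2ccccc2)C(=O)OC)OCCO1 | intermediate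
20 | methyl (8S)-2,4-bis{[2,6-bis(benzyloxy)-3-butanoyl-4-methoxy-5-methylphenyl]methyl}-8-methyl-3,5,7-trioxodecanoate | CC[C@H](C)C(=O)CC(=O)C(Cc1c(OCc2ccccc2)c(C(=O)CCC)c(OC)c(C)c1OCc1ccccc1)C(=O)C(Cc1c(OCc2ccccc2)c(C(=O)CCC)c(OC)c(C)c1OCc1ccccc1)C(=O)OC | intermediate
21 | 2-[(2S)-2-methylbutanoyl]-4,6-bis{[2,6-bis(benzyloxy)-3-butanoyl-4-methoxy-5-methylphenyl]methyl}cyclohexane-1,3,5-trione | CC[C@H](C)C(=O)C1C(=O)C(Cc2c(OCc3ccccc3)c(C(=O)CCC)c(OC)c(C)c2OCc2ccccc2)C(=O)C(Cc2c(OCc3ccccc3)c(C(=O)CCC)c(OC)c(C)c2OCc2ccccc2)C1=O | intermediate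
22 | (2S)-1-(3,5-bis{[2,6-bis(benzyloxy)-3-butanoyl-4-methoxy-5-methylphenyl]methyl}-2,4,6-trihydroxyphenyl)-2-methylbutan-1-one (tetra-O-benzyl agrimol B) | CCCC(=O)c1c(OCc2ccccc2)c(Cc2c(O)c(Cc3c(OCc4ccccc4)c(C)c(OC)c(C(=O)CCC)c3OCc3ccccc3)c(O)c(C(=O)[C@@H](C)CC)c2O)c(OCc2ccccc2)c(C)c1OC | intermediate
23 | agrimol B | CCCC(=O)c1c(O)c(Cc2c(O)c(Cc3c(O)c(C)c(OC)c(C(=O)CCC)c3O)c(O)c(C(=O)[C@@H](C)CC)c2O)c(O)c(C)c1OC | target

**Count**
Total: 13 steps. Longest linear sequence: 10 steps (steps 1–6, then 10–13, from 2,4,6-trihydroxytoluene); the chain branch (steps 7–9) joins at step 10.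

**Steps most likely to fail**

Step 12. O-acylation of the C5 enolate onto the ester (lactonisation) or methoxide-induced retro-Claisen cleavage of the chain could outrun the C-acylation. The fallback gives up chain folding and bridges a preformed central ring. Acid 10 is converted with (COCl)2 and catalytic DMF into (2S)-2-methylbutanoyl chloride F1. This acylates benzene-1,3,5-triol (commercial) under AlCl3 in PhNO2 to (2S)-2-methyl-1-(2,4,6-trihydroxyphenyl)butan-1-one F2. Acid-catalysed double Friedel–Crafts benzylation of F2 with two equivalents of alcohol 8 (catalytic BF3·OEt2, CH2Cl2, 0 °C) at its two free ring carbons then rejoins the route at 22.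

Step 10. O-alkylation of the diketonate, a second alkylation at a carbon that already bears an arm, and ionisation of the labile bromide before it is captured could erode the double alkylation. The fallback replaces substitution by reductive alkylation and starts from aldehyde 7 and diketo ester 17, using catalytic L-proline and Hantzsch ester in EtOH/CH2Cl2 at rt. Knoevenagel condensation at C4 should give methyl 4-(ArCH=)-6-{2-[(2S)-butan-2-yl]-1,3-dioxolan-2-yl}-3,5-dioxohexanoate F3, which is reduced as it forms to 18. The same events at C2 pass through methyl 4-(ArCH2)-2-(ArCH=)-6-{2-[(2S)-butan-2-yl]-1,3-dioxolan-2-yl}-3,5-dioxohexanoate F4 and rejoin the route at 19. A carbon can condense only while it is still CH2, so one arm per carbon is built in and no O-alkyl product can form; steps 5 and 6 are then not needed.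

Step 11. Under the acid needed to open the β-keto dioxolane, the freed 1,3,5-triketone could cyclodehydrate to a pyranone, or the ester could lactonise. The fallback carries C7 at the alcohol level and oxidises last under neutral conditions. It starts from 13, which NaBH4 reduces to (4S)-3-hydroxy-N-methoxy-N,4-dimethylhexanamide F5 (both carbinol epimers are usable). TBSCl/imidazole gives (4S)-3-[(tert-butyldimethylsilyl)oxy]-N-methoxy-N,4-dimethylhexanamide F6. Acylation of dianion 16 as in step 9 gives methyl (8S)-7-[(tert-butyldimethylsilyl)oxy]-8-methyl-3,5-dioxodecanoate F7. Double alkylation with 9 as in step 10 gives methyl (8S)-2,4-bis(ArCH2)-7-[(tert-butyldimethylsilyl)oxy]-8-methyl-3,5-dioxodecanoate F8. HF·pyridine then frees methyl (8S)-2,4-bis(ArCH2)-7-hydroxy-8-methyl-3,5-dioxodecanoate F9, and Dess–Martin periodinane with NaHCO3 oxidises it to rejoin the route at 20.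

**Further compounds**
F1 | step 12 | (2S)-2-methylbutanoyl chloride | CC[C@H](C)C(=O)Cl
F2 | step 12 | (2S)-2-methyl-1-(2,4,6-trihydroxyphenyl)butan-1-one | CC[C@H](C)C(=O)c1c(O)cc(O)cc1O
F3 | step 10 | methyl 4-{[2,6-bis(benzyloxy)-3-butanoyl-4-methoxy-5-methylphenyl]methylidene}-6-{2-[(2S)-butan-2-yl]-1,3-dioxolan-2-yl}-3,5-dioxohexanoate | CC[C@H](C)C1(CC(=O)C(=Cc2c(OCc3ccccc3)c(C(=O)CCC)c(OC)c(C)c2OCc2ccccc2)C(=O)CC(=O)OC)OCCO1
F4 | step 10 | methyl 4-{[2,6-bis(benzyloxy)-3-butanoyl-4-methoxy-5-methylphenyl]methyl}-2-{[2,6-bis(benzyloxy)-3-butanoyl-4-methoxy-5-methylphenyl]methylidene}-6-{2-[(2S)-butan-2-yl]-1,3-dioxolan-2-yl}-3,5-dioxohexanoate | CC[C@H](C)C1(CC(=O)C(Cc2c(OCc3ccccc3)c(C(=O)CCC)c(OC)c(C)c2OCc2ccccc2)C(=O)C(=Cc2c(OCc3ccccc3)c(C(=O)CCC)c(OC)c(C)c2OCc2ccccc2)C(=O)OC)OCCO1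
F5 | step 11 | (4S)-3-hydroxy-N-methoxy-N,4-dimethylhexanamide | CC[C@H](C)C(O)CC(=O)N(C)OC
F6 | step 11 | (4S)-3-[(tert-butyldimethylsilyl)oxy]-N-methoxy-N,4-dimethylhexanamide | CC[C@H](C)C(O[Si](C)(C)C(C)(C)C)CC(=O)N(C)OC
F7 | step 11 | methyl (8S)-7-[(tert-butyldimethylsilyl)oxy]-8-methyl-3,5-dioxodecanoate | CC[C@H](C)C(O[Si](C)(C)C(C)(C)C)CC(=O)CC(=O)CC(=O)OC
F8 | step 11 | methyl (8S)-2,4-bis{[2,6-bis(benzyloxy)-3-butanoyl-4-methoxy-5-methylphenyl]methyl}-7-[(tert-butyldimethylsilyl)oxy]-8-methyl-3,5-dioxodecanoate | CC[C@H](C)C(O[Si](C)(C)C(C)(C)C)CC(=O)C(Cc1c(OCc2ccccc2)c(C(=O)CCC)c(OC)c(C)c1OCc1ccccc1)C(=O)C(Cc1c(OCc2ccccc2)c(C(=O)CCC)c(OC)c(C)c1OCc1ccccc1)C(=O)OC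
F9 | step 11 | methyl (8S)-2,4-bis{[2,6-bis(benzyloxy)-3-butanoyl-4-methoxy-5-methylphenyl]methyl}-7-hydroxy-8-methyl-3,5-dioxodecanoate | CC[C@H](C)C(O)CC(=O)C(Cc1c(OCc2ccccc2)c(C(=O)CCC)c(OC)c(C)c1OCc1ccccc1)C(=O)C(Cc1c(OCc2ccccc2)c(C(=O)CCC)c(OC)c(C)c1OCc1ccccc1)C(=O)OC
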